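**Plan**

- Ring numbering as in the target: C1 (CO2H), C2 (4-hydroxyphenyl), C3 (lactate ester), C4 (3,4-dihydroxyphenyl); the four substituents alternate faces (all-trans).
- Retrosynthesis: first the protecting groups (benzyl, tert-butyl), then the ester C–O bond between the C3 carboxyl and the lactate carbon (Mitsunobu), then the ring bond C2–C3, which is replaced by a nitrogen bridge (C2–N–C3) to give a pyrrolidine; last, the pyrrolidine bonds C1–C2 and C3–C4 are cut to a glycine aldimine and a caffeate ester.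
- Enabling feature: C2 is benzylic, C3 is α to an ester carbonyl, and the two are 1,4-related through C1 and C4. The N-bridged precursor is therefore the [3+2] adduct of an azomethine ylide and a cinnamate, and loss of N2 from its 1,1-diazene leaves a doubly stabilised 1,4-biradical that closes the four-membered ring.
- Forward order: imine + enoate → pyrrolidine (five-membered ring, four stereocentres) → nitrogen-deletion ring contraction to the cyclobutane → epimerisation of C3 and selective saponification → Mitsunobu attachment of the danshensu unit → acidolysis and hydrogenolysis.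
- Stereochemistry: C1, C2 and C4 come from the ligand-controlled, exo-selective copper-catalysed cycloaddition and pass through the contraction with retention; C3 is set thermodynamically (all-trans); the (S) lactate centre arises by SN2 inversion of natural (R)-danshensu.

Key step: step 4

Remark: sodium (R)-danshensu and both antipodes of the ferrocenyl oxazoline phosphine ligand are taken as catalogue compounds; the ligand antipode that delivers the (2R,3R,4S,5S) adduct is fixed by a pilot run.

**Step 1**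
Reactants: 1 4-(benzyloxy)benzaldehyde; 2 glycine methyl ester hydrochloride
Product: 3 methyl (E)-N-[4-(benzyloxy)benzylidene]glycinate
Conditions: Et3N (1.1 equiv), 4 Å molecular sieves, CH2Cl2, rt
Reagents that add atoms: none
Why: Imine condensation of the amine freed by Et3N with the aromatic aldehyde, the sieves taking up the water, should give the conjugated (E)-aldimine.

**Step 2**
Reactants: 4 3,4-bis(benzyloxy)benzaldehyde; 5 tert-butyl (triphenylphosphoranylidene)acetate
Product: 6 tert-butyl (E)-3-[3,4-bis(benzyloxy)phenyl]prop-2-enoate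
Conditions: toluene, 90 °C
Reagents that add atoms: none
Why: Wittig olefination with an ester-stabilised ylide is reliably (E)-selective with aryl aldehydes.

**Step 3**
Reactants: 3 methyl (E)-N-[4-(benzyloxy)benzylidene]glycinate; 6 tert-butyl (E)-3-[3,4-bis(benzyloxy)phenyl]prop-2-enoate
Product: 7 4-tert-butyl 2-methyl (2R,3R,4S,5S)-5-[4-(benzyloxy)phenyl]-3-[3,4-bis(benzyloxy)phenyl]pyrrolidine-2,4-dicarboxylate
Conditions: Cu(CH3CN)4PF6 (5 mol %), (R,Rp)-2-{2-[bis(3,5-bis(trifluoromethyl)phenyl)phosphanyl]ferrocenyl}-4-isopropyl-4,5-dihydrooxazole (5.5 mol %), iPr2NEt (20 mol %), THF, −20 °C to rt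
Reagents that add atoms: none
Why: Catalytic asymmetric azomethine ylide 1,3-dipolar cycloaddition: the N,O-chelated W-shaped ylide of 3 bonds its glycinate carbon to the β-carbon of 6 (2,5-cis from the ylide geometry, 3,4-trans from the (E)-alkene), the exo approach favoured by the bulky tert-butyl ester and the P,N ligand on monovalent copper should place the C3 aryl cis to the C5 aryl, and the ligand fixes the face, giving the (2R,3R,4S,5S) series.

**Step 4**
Reactants: 7 4-tert-butyl 2-methyl (2R,3R,4S,5S)-5-[4-(benzyloxy)phenyl]-3-[3,4-bis(benzyloxy)phenyl]pyrrolidine-2,4-dicarboxylate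
Product: 9 1-tert-butyl 3-methyl (1R,2S,3R,4R)-2-[4-(benzyloxy)phenyl]-4-[3,4-bis(benzyloxy)phenyl]cyclobutane-1,3-dicarboxylate, via isodiazene 8 (not isolated)
Conditions: PhI(OH)OTs (2.5 equiv), H2NCO2NH4 (8 equiv), CF3CH2OH, 80 °C
Reagents that add atoms: none
Why: PhI(OH)OTs and ammonia (released from the carbamate) form an electrophilic iodonitrene that aminates the ring NH of 7 and is oxidised on to the 1,1-diazene 8, which loses N2 to a singlet 1,4-biradical whose benzylic terminus (former C5) and α-ester terminus (former C2) recombine, creating the cyclobutane bond between the carbon bearing the 4-(benzyloxy)phenyl group and the carbon bearing CO2Me. The closest known reaction type is the iodonitrene-mediated nitrogen deletion (ring contraction) of 5-aryl-pyrrolidine-2-carboxylates made by azomethine ylide cycloaddition, itself a variant of classical 1,1-diazene extrusion. The four-membered ring is closed by radical–radical recombination of the 1,4-biradical, i.e. a five-to-four ring contraction in which the nitrogen bridge leaves as N2. Both carbons that are joined should keep their configuration because the singlet biradical collapses faster than it rotates about its C–C bonds (retention at each terminus), and the two inner carbons are untouched, so 9 has CO2tBu trans to both aryl groups, the aryl groups cis to each other and CO2Me cis to both; erosion at the ester terminus would be harmless because that centre is equilibrated in step 5. The step needs recombination to outrun β-scission of the biradical into two cinnamates and N-transfer to outrun oxidation of the amine or the arenes: the aryl and ester groups at the two α-carbons make N2 loss easy at 80 °C, the excess ammonium carbamate buffers the sulfonic acid, and all phenols are capped as benzyl ethers.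

**Step 5**
Reactants: 9 1-tert-butyl 3-methyl (1R,2S,3R,4R)-2-[4-(benzyloxy)phenyl]-4-[3,4-bis(benzyloxy)phenyl]cyclobutane-1,3-dicarboxylate
Product: 11 (1S,2S,3R,4R)-2-[4-(benzyloxy)phenyl]-4-[3,4-bis(benzyloxy)phenyl]-3-(tert-butoxycarbonyl)cyclobutane-1-carboxylic acid, via all-trans diester 10 (not isolated)
Conditions: NaOMe (0.3 equiv), MeOH/THF, 50 °C; then LiOH (3 equiv), H2O, 40 °C; then aq. HCl to pH 3, 0 °C
Reagents that add atoms: lithium hydroxide, [Li+].[OH-]
Why: Base-mediated ester epimerisation followed by chemoselective saponification: methoxide reversibly enolises the CO2Me-bearing carbon, which should relax from the face crowded by both aryl groups to the all-trans arrangement (thermodynamic control of C3), and hydroxide then cleaves only the methyl ester because the tert-butyl ester resists acyl addition.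

**Step 6**
Reactants: 12 sodium (2R)-3-(3,4-dihydroxyphenyl)-2-hydroxypropanoate
Product: 13 benzyl (2R)-3-[3,4-bis(benzyloxy)phenyl]-2-hydroxypropanoate
Conditions: BnBr (3.3 equiv), K2CO3 (2.2 equiv), DMF, rt, under N2
Reagents that add atoms: benzyl bromide, BrCc1ccccc1
Why: Williamson etherification and carboxylate O-alkylation: carbonate ionises only the phenols, the carboxylate is already anionic and the secondary alcohol stays un-ionised, so three benzyl groups should be installed without touching the stereocentre.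

**Step 7**
Reactants: 11 (1S,2S,3R,4R)-2-[4-(benzyloxy)phenyl]-4-[3,4-bis(benzyloxy)phenyl]-3-(tert-butoxycarbonyl)cyclobutane-1-carboxylic acid; 13 benzyl (2R)-3-[3,4-bis(benzyloxy)phenyl]-2-hydroxypropanoate
Product: 14 1-tert-butyl 3-{(2S)-1-(benzyloxy)-3-[3,4-bis(benzyloxy)phenyl]-1-oxopropan-2-yl} (1R,2S,3S,4R)-2-[4-(benzyloxy)phenyl]-4-[3,4-bis(benzyloxy)phenyl]cyclobutane-1,3-dicarboxylate
Conditions: PPh3 (1.5 equiv), DIAD (1.5 equiv), THF, 0 °C to rt
Reagents that add atoms: none
Why: Mitsunobu esterification: the alcohol of 13 is activated as its alkoxyphosphonium ion and displaced by the carboxylate of 11 in an SN2 step, so the (R) carbinol centre is inverted to the required (S) ester while the ring carboxyl is never activated as an acyl electrophile.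

**Step 8**
Reactants: 14 (the tert-butyl ester from step 7)
Product: 15 (1R,2R,3S,4S)-2-[4-(benzyloxy)phenyl]-4-[3,4-bis(benzyloxy)phenyl]-3-({(2S)-1-(benzyloxy)-3-[3,4-bis(benzyloxy)phenyl]-1-oxopropan-2-yl}oxycarbonyl)cyclobutane-1-carboxylic acid
Conditions: CF3CO2H/CH2Cl2 (1:4), 0 °C to rt
Reagents that add atoms: none
Why: Acidolysis of a tert-butyl ester (alkyl–oxygen cleavage with loss of isobutene) should leave the aryl benzyl ethers, the benzyl ester and the secondary alkyl ester intact.

**Step 9**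
Reactants: 15 (the acid from step 8)
Product: 16 (1R,2R,3S,4S)-3-{[(1S)-1-carboxy-2-(3,4-dihydroxyphenyl)ethoxy]carbonyl}-4-(3,4-dihydroxyphenyl)-2-(4-hydroxyphenyl)cyclobutane-1-carboxylic acid
Conditions: H2 (1 atm), Pd/C (10 wt %), THF/MeOH, rt
Reagents that add atoms: none
Why: Catalytic hydrogenolysis should cleave the five aryl benzyl ethers and the benzyl ester at their benzylic C–O bonds, while the cyclobutane C–C bonds, the homobenzylic lactate C–O bond and all stereocentres are unaffected.

**Compound list**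

1 | 4-(benzyloxy)benzaldehyde | O=Cc1ccc(OCc2ccccc2)cc1 | starting material
2 | glycine methyl ester hydrochloride | COC(=O)CN.Cl | starting material
3 | methyl (E)-N-[4-(benzyloxy)benzylidene]glycinate | COC(=O)C/N=C/c1ccc(OCc2ccccc2)cc1 | intermediate
4 | 3,4-bis(benzyloxy)benzaldehyde | O=Cc1ccc(OCc2ccccc2)c(OCc2ccccc2)c1 | starting material
5 | tert-butyl (triphenylphosphoranylidene)acetate | CC(C)(C)OC(=O)C=P(c1ccccc1)(c1ccccc1)c1ccccc1 | starting material
6 | tert-butyl (E)-3-[3,4-bis(benzyloxy)phenyl]prop-2-enoate | CC(C)(C)OC(=O)/C=C/c1ccc(OCc2ccccc2)c(OCc2ccccc2)c1 | intermediate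
7 | 4-tert-butyl 2-methyl (2R,3R,4S,5S)-5-[4-(benzyloxy)phenyl]-3-[3,4-bis(benzyloxy)phenyl]pyrrolidine-2,4-dicarboxylate (exo adduct: 2,5-cis, 2,3-cis, 3,4-trans, 4,5-trans) | CC(C)(C)OC(=O)[C@@H]1[C@@H](c2ccc(OCc3ccccc3)cc2)N[C@@H](C(=O)OC)[C@H]1c1ccc(OCc2ccccc2)c(OCc2ccccc2)c1 | intermediate
8 | 4-tert-butyl 2-methyl (2R,3R,4S,5S)-1-azanidylidene-5-[4-(benzyloxy)phenyl]-3-[3,4-bis(benzyloxy)phenyl]pyrrolidin-1-ium-2,4-dicarboxylate (1,1-diazene of 7) | CC(C)(C)OC(=O)[C@@H]1[C@@H](c2ccc(OCc3ccccc3)cc2)[N+](=[N-])[C@@H](C(=O)OC)[C@H]1c1ccc(OCc2ccccc2)c(OCc2ccccc2)c1 | intermediate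
9 | 1-tert-butyl 3-methyl (1R,2S,3R,4R)-2-[4-(benzyloxy)phenyl]-4-[3,4-bis(benzyloxy)phenyl]cyclobutane-1,3-dicarboxylate (CO2Me cis to both aryl groups) | CC(C)(C)OC(=O)[C@@H]1[C@@H](c2ccc(OCc3ccccc3)cc2)[C@@H](C(=O)OC)[C@H]1c1ccc(OCc2ccccc2)c(OCc2ccccc2)c1 | intermediate
10 | 1-tert-butyl 3-methyl (1R,2S,3S,4R)-2-[4-(benzyloxy)phenyl]-4-[3,4-bis(benzyloxy)phenyl]cyclobutane-1,3-dicarboxylate (all-trans) | CC(C)(C)OC(=O)[C@@H]1[C@@H](c2ccc(OCc3ccccc3)cc2)[C@H](C(=O)OC)[C@H]1c1ccc(OCc2ccccc2)c(OCc2ccccc2)c1 | intermediate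
11 | (1S,2S,3R,4R)-2-[4-(benzyloxy)phenyl]-4-[3,4-bis(benzyloxy)phenyl]-3-(tert-butoxycarbonyl)cyclobutane-1-carboxylic acid (all-trans) | CC(C)(C)OC(=O)[C@@H]1[C@@H](c2ccc(OCc3ccccc3)cc2)[C@H](C(=O)O)[C@H]1c1ccc(OCc2ccccc2)c(OCc2ccccc2)c1 | intermediate
12 | sodium (2R)-3-(3,4-dihydroxyphenyl)-2-hydroxypropanoate (sodium (R)-danshensu) | [Na+].[O-]C(=O)[C@H](O)Cc1ccc(O)c(O)c1 | starting material
13 | benzyl (2R)-3-[3,4-bis(benzyloxy)phenyl]-2-hydroxypropanoate | O=C(OCc1ccccc1)[C@H](O)Cc1ccc(OCc2ccccc2)c(OCc2ccccc2)c1 | intermediate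
14 | 1-tert-butyl 3-{(2S)-1-(benzyloxy)-3-[3,4-bis(benzyloxy)phenyl]-1-oxopropan-2-yl} (1R,2S,3S,4R)-2-[4-(benzyloxy)phenyl]-4-[3,4-bis(benzyloxy)phenyl]cyclobutane-1,3-dicarboxylate | CC(C)(C)OC(=O)[C@@H]1[C@@H](c2ccc(OCc3ccccc3)cc2)[C@H](C(=O)O[C@@H](Cc2ccc(OCc3ccccc3)c(OCc3ccccc3)c2)C(=O)OCc2ccccc2)[C@H]1c1ccc(OCc2ccccc2)c(OCc2ccccc2)c1 | intermediate
15 | (1R,2R,3S,4S)-2-[4-(benzyloxy)phenyl]-4-[3,4-bis(benzyloxy)phenyl]-3-({(2S)-1-(benzyloxy)-3-[3,4-bis(benzyloxy)phenyl]-1-oxopropan-2-yl}oxycarbonyl)cyclobutane-1-carboxylic acid | OC(=O)[C@@H]1[C@@H](c2ccc(OCc3ccccc3)cc2)[C@H](C(=O)O[C@@H](Cc2ccc(OCc3ccccc3)c(OCc3ccccc3)c2)C(=O)OCc2ccccc2)[C@H]1c1ccc(OCc2ccccc2)c(OCc2ccccc2)c1 | intermediate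
16 | (1R,2R,3S,4S)-3-{[(1S)-1-carboxy-2-(3,4-dihydroxyphenyl)ethoxy]carbonyl}-4-(3,4-dihydroxyphenyl)-2-(4-hydroxyphenyl)cyclobutane-1-carboxylic acid | O=C(O)[C@@H]1[C@@H](c2ccc(O)cc2)[C@H](C(=O)O[C@@H](Cc2ccc(O)c(O)c2)C(=O)O)[C@H]1c1ccc(O)c(O)c1 | target

**Count**

Total steps: 9. Longest linear sequence: 7 steps (steps 1, 3, 4, 5, 7, 8, 9).

**Steps most likely to fail**

Step 3. The ester may slip under the metal (endo mode), which would place the two aryl groups trans on the ring, and the electron-rich β-aryl enoate may add so slowly that unselective pathways compete. The fallback sets out from 6 (with 3) and returns at 10. Triplet-sensitised E→Z isomerisation of 6 (Ir(ppy)3, blue light, THF) would give tert-butyl (Z)-3-[3,4-bis(benzyloxy)phenyl]prop-2-enoate F1. The well-documented endo-selective silver-catalysed cycloaddition (AgOAc, (S)-QUINAP or its antipode, iPr2NEt, THF) of 3 to this (Z)-alkene puts ester and aryl both under the dipole and should give the all-cis pyrrolidine F2, in which the aryl groups are cis regardless of exo control. NaOMe in MeOH at 60 °C should then equilibrate both ester-bearing carbons to the all-trans pyrrolidine F3. Ring contraction of F3 under the conditions of step 4, through its 1,1-diazene F4, should give 10 directly, which is saponified as in the second half of step 5.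

Step 4. The 1,4-biradical may undergo β-scission to two cinnamates instead of closing, and the hot, oxidising trivalent-iodine medium may dehydrogenate the amine or attack the alkoxy-arenes. The fallback sets out from 7 and returns at 9, separating N–N bond formation from N2 loss. N-Nitrosation (tBuONO, THF, rt) would give the N-nitrosopyrrolidine F5. Reduction (Zn, AcOH/MeOH, 0 °C) would give the N-aminopyrrolidine F6. Oxidation with tBuOCl/Et3N in Et2O at −78 °C would generate the same 1,1-diazene 8 in a cold, non-acidic medium, where loss of N2 on slow warming should favour closure to 9 over fragmentation.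

Step 7. The activated β-aryl lactate may eliminate to the cinnamate, or the hindered partners may react slowly with incomplete inversion. The fallback sets out from 11 and returns at 14; it forms the ester by acyl transfer with retention, using the (S)-alcohol made separately. 4-Bromo-1,2-bis(benzyloxy)benzene and Mg in THF would give the Grignard reagent F7. Its CuBr·SMe2-mediated addition to C3 of methyl (S)-glycidate at −40 °C would give methyl (2S)-3-[3,4-bis(benzyloxy)phenyl]-2-hydroxypropanoate F8 with the stereocentre untouched. Ti(OiPr)4-catalysed transesterification with BnOH would give the benzyl ester F9. Steglich esterification of 11 with F9 (DCC, DMAP, CH2Cl2, 0 °C) should then give 14.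

**Further compounds**

F1 | step 3 | tert-butyl (Z)-3-[3,4-bis(benzyloxy)phenyl]prop-2-enoate | CC(C)(C)OC(=O)/C=C\c1ccc(OCc2ccccc2)c(OCc2ccccc2)c1
F2 | step 3 | 4-tert-butyl 2-methyl (2R,3R,4R,5S)-5-[4-(benzyloxy)phenyl]-3-[3,4-bis(benzyloxy)phenyl]pyrrolidine-2,4-dicarboxylate (all-cis) | CC(C)(C)OC(=O)[C@H]1[C@@H](c2ccc(OCc3ccccc3)cc2)N[C@@H](C(=O)OC)[C@H]1c1ccc(OCc2ccccc2)c(OCc2ccccc2)c1
F3 | step 3 | 4-tert-butyl 2-methyl (2S,3R,4S,5S)-5-[4-(benzyloxy)phenyl]-3-[3,4-bis(benzyloxy)phenyl]pyrrolidine-2,4-dicarboxylate (all-trans) | CC(C)(C)OC(=O)[C@@H]1[C@@H](c2ccc(OCc3ccccc3)cc2)N[C@H](C(=O)OC)[C@H]1c1ccc(OCc2ccccc2)c(OCc2ccccc2)c1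
F4 | step 3 | 4-tert-butyl 2-methyl (2S,3R,4S,5S)-1-azanidylidene-5-[4-(benzyloxy)phenyl]-3-[3,4-bis(benzyloxy)phenyl]pyrrolidin-1-ium-2,4-dicarboxylate (1,1-diazene of F3) | CC(C)(C)OC(=O)[C@@H]1[C@@H](c2ccc(OCc3ccccc3)cc2)[N+](=[N-])[C@H](C(=O)OC)[C@H]1c1ccc(OCc2ccccc2)c(OCc2ccccc2)c1
F5 | step 4 | 4-tert-butyl 2-methyl (2R,3R,4S,5S)-5-[4-(benzyloxy)phenyl]-3-[3,4-bis(benzyloxy)phenyl]-1-nitrosopyrrolidine-2,4-dicarboxylate | CC(C)(C)OC(=O)[C@@H]1[C@@H](c2ccc(OCc3ccccc3)cc2)N(N=O)[C@@H](C(=O)OC)[C@H]1c1ccc(OCc2ccccc2)c(OCc2ccccc2)c1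
F6 | step 4 | 4-tert-butyl 2-methyl (2R,3R,4S,5S)-1-amino-5-[4-(benzyloxy)phenyl]-3-[3,4-bis(benzyloxy)phenyl]pyrrolidine-2,4-dicarboxylate | CC(C)(C)OC(=O)[C@@H]1[C@@H](c2ccc(OCc3ccccc3)cc2)N(N)[C@@H](C(=O)OC)[C@H]1c1ccc(OCc2ccccc2)c(OCc2ccccc2)c1
F7 | step 7 | [3,4-bis(benzyloxy)phenyl]magnesium bromide | Br[Mg]c1ccc(OCc2ccccc2)c(OCc2ccccc2)c1
F8 | step 7 | methyl (2S)-3-[3,4-bis(benzyloxy)phenyl]-2-hydroxypropanoate | COC(=O)[C@@H](O)Cc1ccc(OCc2ccccc2)c(OCc2ccccc2)c1
F9 | step 7 | benzyl (2S)-3-[3,4-bis(benzyloxy)phenyl]-2-hydroxypropanoate | O=C(OCc1ccccc1)[C@@H](O)Cc1ccc(OCc2ccccc2)c(OCc2ccccc2)c1
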